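**Strategy.** Flavan numbering is used (ring A fused, ring B on C2, ring D on C4). In the target, H-4 and the 3-OH are cis and both anti to ring B: the signature of a syn hydroboration of a 4-aryl-2H-chromene. Everything rests on the C4–C4a disconnection of that chromene to an alkyne: a gold-catalysed 6-endo-dig hydroarylation, in which the ring A carbon para to its benzyloxy group attacks the alkyne carbon bearing ring D, closes the pyran ring in one operation. The precursor is a linear, fully benzylated (R)-1,3-diarylpropargyl aryl ether whose single stereocentre (future C2) comes from a copper-catalysed asymmetric propargylic etherification.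

Key step: step 6

Assumption: the sense of induction in step 4 is not derived here; the ligand is written as (R,R)-Ph-pybox, and its mirror image is used if a trial run shows that it is the one giving (S)-9.

**Step 1**
Reactants: 1 2-methoxyresorcinol (2-methoxybenzene-1,3-diol)
Product: 2 1,3-bis(benzyloxy)-2-methoxybenzene
Conditions: BnBr (2.2 equiv), K2CO3, DMF, 60 °C
Reagents that add atoms: benzyl bromide, BrCc1ccccc1
Why: Williamson ether synthesis on both phenols; no stereocentre is involved.

**Step 2**
Reactants: 2 1,3-bis(benzyloxy)-2-methoxybenzene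
Product: 3 1,3-bis(benzyloxy)-4-iodo-2-methoxybenzene
Conditions: NIS (1.0 equiv), TFA (cat.), MeCN, 0 °C to rt, dark
Reagents that add atoms: N-iodosuccinimide, O=C1CCC(=O)N1I
Why: Electrophilic aromatic iodination at C4, which is ortho to one benzyloxy group and para to the other (C5 is meta to both); one equivalent of NIS should limit the reaction to monoiodination.

**Step 3**
Reactants: 4 3,4-bis(benzyloxy)benzaldehyde; 5 ethynylmagnesium bromide
Product: 7 racemic 1-[3,4-bis(benzyloxy)phenyl]prop-2-yn-1-yl acetate, via bromomagnesium alkoxide 6 (not isolated)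
Conditions: 5 (1.1 equiv), THF, 0 °C; then Ac2O (1.5 equiv), 0 °C to rt
Reagents that add atoms: acetic anhydride, CC(=O)OC(C)=O
Why: Grignard addition to the aldehyde followed by O-acylation of the alkoxide in the same flask; the racemate suffices because step 4 is enantioconvergent.

**Step 4**
Reactants: 7 racemic propargylic acetate; 8 3-(benzyloxy)phenol
Product: 9 (S)-4-{1-[3-(benzyloxy)phenoxy]prop-2-yn-1-yl}-1,2-bis(benzyloxy)benzene
Conditions: Cu(OTf)·1/2C6H6 (5 mol%), (R,R)-Ph-pybox (10 mol%), iPr2NEt (1.2 equiv), 8 (1.5 equiv), CH2Cl2, −20 °C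
Reagents that add atoms: none
Why: Copper-catalysed enantioselective propargylic etherification: the copper acetylide of 7 loses acetate to give a copper allenylidene (monovalent copper), and the phenol oxygen adds to its γ-carbon on the face left open by the pybox ligand, so both enantiomers of 7 converge on one ether and the future C2 stereocentre is set under catalyst control.

**Step 5**
Reactants: 9 (S)-terminal propargyl aryl ether; 3 1,3-bis(benzyloxy)-4-iodo-2-methoxybenzene
Product: 10 (R)-1,3-bis(benzyloxy)-4-{3-[3-(benzyloxy)phenoxy]-3-[3,4-bis(benzyloxy)phenyl]prop-1-yn-1-yl}-2-methoxybenzene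
Conditions: PdCl2(PPh3)2 (3 mol%), CuI (5 mol%), Et3N, THF, 40 °C
Reagents that add atoms: none
Why: Sonogashira coupling of the terminal alkyne with the aryl iodide; the stereocentre is not touched (the descriptor changes from S to R only because the disubstituted alkynyl group now outranks the aryl group).

**Step 6**
Reactants: 10 (R)-1,3-diarylpropargyl aryl ether
Product: 11 (S)-7-(benzyloxy)-4-[2,4-bis(benzyloxy)-3-methoxyphenyl]-2-[3,4-bis(benzyloxy)phenyl]-2H-chromene
Conditions: [(JohnPhos)Au(NCMe)]SbF6 (3 mol%; JohnPhos = (2-biphenylyl)di-tert-butylphosphine), CH2Cl2, 0 °C to rt, dark; filtration through basic alumina, used at once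
Reagents that add atoms: none
Why: The cationic monovalent gold centre π-activates the alkyne, and the ring A carbon that is para to the benzyloxy group and ortho to the ether oxygen attacks anti to gold at the alkyne carbon bearing ring D; rearomatisation and protodeauration of the vinyl–gold species release the 2H-chromene. The closest known reaction type is the gold-catalysed intramolecular hydroarylation (Friedel–Crafts-type alkenylation) of aryl propargyl ethers to 2H-chromenes. The pyran ring is closed in the 6-endo-dig mode, favoured over 5-exo-dig because ring D stabilises positive charge at the carbon it bears. No new stereocentre is formed, and the C2 stereocentre from step 4 should be preserved because neither its C–O nor its C–H bond takes part, in contrast to a thermal propargyl Claisen pathway. The step needs site selectivity on ring A, secured by the para-directing benzyloxy group and by the peri clash that a 5-benzyloxy group would have with the 4-aryl group, and chemoselectivity over capture of the alkyne by the ortho-benzyloxy oxygen of ring D, secured by a phosphine–gold catalyst at 0 °C under which benzyl transfer is slow.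

**Step 7**
Reactants: 11 (S)-4-aryl-2H-chromene
Product: 13 (2R,3S,4S)-7-(benzyloxy)-4-[2,4-bis(benzyloxy)-3-methoxyphenyl]-2-[3,4-bis(benzyloxy)phenyl]chroman-3-ol, via C3 alkylborane 12 (not isolated)
Conditions: BH3·THF (3 equiv), THF, 0 °C to rt; then NaOH (aq), H2O2, 0 °C to rt
Reagents that add atoms: hydrogen peroxide, OO; borane–THF, B.C1CCOC1 (its boron is held only in 12)
Why: Hydroboration–oxidation: borane adds syn across C3=C4 with boron on C3 (C4 is fully substituted) from the face anti to ring B on C2, and oxidation proceeds with retention, so H-4 and the 3-OH end up cis to each other and trans to ring B, which sets C3 and C4 (2,3-trans, 3,4-trans) under control of C2.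

**Step 8**
Reactants: 13 pentabenzyl ether
Product: 14 (2R,3S,4R)-2-(3,4-dihydroxyphenyl)-4-(2,4-dihydroxy-3-methoxyphenyl)chroman-3,7-diol (CNP0124388.1)
Conditions: H2 (1 atm), Pd(OH)2/C, THF/MeOH, rt; work-up under argon
Reagents that add atoms: none
Why: Catalytic hydrogenolysis of the five benzyl ethers; the methyl ether, the ring C2–O bond and the C4–aryl bond are expected to survive as in benzylated flavan-3-ols, and no stereocentre is touched (the C4 descriptor changes from S to R only through the CIP priorities).

**Compound list**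

1 | 2-methoxyresorcinol | COc1c(O)cccc1O | starting material
2 | 1,3-bis(benzyloxy)-2-methoxybenzene | COc1c(OCc2ccccc2)cccc1OCc1ccccc1 | intermediate
3 | 1,3-bis(benzyloxy)-4-iodo-2-methoxybenzene | COc1c(OCc2ccccc2)ccc(I)c1OCc1ccccc1 | intermediate
4 | 3,4-bis(benzyloxy)benzaldehyde | O=Cc1ccc(OCc2ccccc2)c(OCc2ccccc2)c1 | starting material
5 | ethynylmagnesium bromide | C#C[Mg]Br | starting material
6 | bromomagnesium 1-[3,4-bis(benzyloxy)phenyl]prop-2-yn-1-olate (racemic, not isolated) | C#CC(O[Mg]Br)c1ccc(OCc2ccccc2)c(OCc2ccccc2)c1 | intermediate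
7 | 1-[3,4-bis(benzyloxy)phenyl]prop-2-yn-1-yl acetate (racemic) | CC(=O)OC(C#C)c1ccc(OCc2ccccc2)c(OCc2ccccc2)c1 | intermediate
8 | 3-(benzyloxy)phenol | Oc1cccc(OCc2ccccc2)c1 | starting material
9 | (S)-4-{1-[3-(benzyloxy)phenoxy]prop-2-yn-1-yl}-1,2-bis(benzyloxy)benzene | O(c1cccc(OCc2ccccc2)c1)[C@H](c1ccc(OCc2ccccc2)c(OCc2ccccc2)c1)C#C | intermediate
10 | (R)-1,3-bis(benzyloxy)-4-{3-[3-(benzyloxy)phenoxy]-3-[3,4-bis(benzyloxy)phenyl]prop-1-yn-1-yl}-2-methoxybenzene | O(c1cccc(OCc2ccccc2)c1)[C@H](c1ccc(OCc2ccccc2)c(OCc2ccccc2)c1)C#Cc1ccc(OCc2ccccc2)c(OC)c1OCc1ccccc1 | intermediate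
11 | (S)-7-(benzyloxy)-4-[2,4-bis(benzyloxy)-3-methoxyphenyl]-2-[3,4-bis(benzyloxy)phenyl]-2H-chromene | C(c1ccccc1)Oc1ccc2c(c1)O[C@H](c1ccc(OCc3ccccc3)c(OCc3ccccc3)c1)C=C2c1ccc(OCc2ccccc2)c(OC)c1OCc1ccccc1 | intermediate
12 | [7-(benzyloxy)-4-(2,4-bis(benzyloxy)-3-methoxyphenyl)-2-(3,4-bis(benzyloxy)phenyl)chroman-3-yl]borane, BH2 on C3 trans to both neighbouring aryl groups, configuration as in 13 (not isolated) | COc1c(OCc2ccccc2)ccc([C@@H]2c3ccc(OCc4ccccc4)cc3O[C@H](c3ccc(OCc4ccccc4)c(OCc4ccccc4)c3)[C@H]2B)c1OCc1ccccc1 | intermediate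
13 | (2R,3S,4S)-7-(benzyloxy)-4-[2,4-bis(benzyloxy)-3-methoxyphenyl]-2-[3,4-bis(benzyloxy)phenyl]chroman-3-ol | COc1c(OCc2ccccc2)ccc([C@@H]2c3ccc(OCc4ccccc4)cc3O[C@H](c3ccc(OCc4ccccc4)c(OCc4ccccc4)c3)[C@H]2O)c1OCc1ccccc1 | intermediate
14 | (2R,3S,4R)-2-(3,4-dihydroxyphenyl)-4-(2,4-dihydroxy-3-methoxyphenyl)chroman-3,7-diol | COc1c(O)ccc([C@@H]2c3ccc(O)cc3O[C@H](c3ccc(O)c(O)c3)[C@H]2O)c1O | target

**Total step count:** 8

**Longest linear sequence:** 6 steps (steps 3 to 8 from aldehyde 4; equally steps 1, 2, 5 to 8 from 1)

**Steps most likely to fail**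

Step 6 (key step). What may go wrong: loss of configuration at C2 through gold- or acid-assisted ionisation of the doubly activated C–O bond or through isomerisation of the 2H-chromene; ring closure at the ring A carbon between the two oxygens; capture of the activated alkyne by the ortho-benzyloxy oxygen of ring D with benzyl transfer. The fallback sets out from 10 and comes back at 13, so that it replaces steps 6 and 7 and still closes the pyran ring through the C4–C4a bond. Semihydrogenation of 10 (H2, Pd/CaCO3 poisoned with Pb(OAc)2, quinoline, EtOAc) should give the (S,Z)-allyl aryl ether F1. Jacobsen epoxidation of its cis-styrenyl double bond ((S,S)-(salen)MnCl, buffered NaOCl, 4-phenylpyridine N-oxide, CH2Cl2, 0 °C) should give the epoxide F2, with the C3 oxygen installed under catalyst control. Treatment of crude F2 with BF3·OEt2 (CH2Cl2, −78 °C) or hexafluoroisopropanol should open the epoxide at the ring D benzylic carbon and let ring A close the ring by a 6-endo Friedel–Crafts attack. The chair-like closure of the stabilised benzylic cation is expected to give the all-equatorial 2,3-trans-3,4-trans alcohol 13. Because C4 is set again in the ring closure, cis/trans leakage in the epoxidation would do no harm.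

Step 4. What may go wrong: Friedel–Crafts C-propargylation of the electron-rich phenol in place of O-alkylation, and erosion of the enantiomeric purity by uncatalysed ionisation of the electron-rich acetate. The fallback sets out from 3 and 4 and comes back at 10, so that it replaces steps 3, 4 and 5. Sonogashira coupling of 3 with ethynyltrimethylsilane (PdCl2(PPh3)2, CuI, Et3N, THF) should give the silyl alkyne F3, and desilylation (K2CO3, MeOH) the aryl alkyne F4. Addition of the alkynylzinc reagent from F4 to aldehyde 4 (Et2Zn, (R)-BINOL, Ti(OiPr)4, toluene/CH2Cl2; the ligand antipode if the sense proves opposite) should give the (S)-propargylic alcohol F5. Mitsunobu etherification of F5 with phenol 8 (PPh3, DIAD, toluene, −20 °C) should proceed with inversion to (R)-10.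

Step 7. What may go wrong: slow hydroboration of the hindered triaryl-substituted double bond, β-elimination of the C3 borane with opening of the pyran ring, and incomplete facial selectivity. The fallback sets out from 11 and comes back at 13. Epoxidation with dimethyldioxirane (acetone/CH2Cl2, −40 °C) on the face anti to ring B should give the 3,4-epoxide F6, which is used crude. Hydrogenolysis of its benzylic C4–O bond over Raney nickel (H2, EtOH/EtOAc, rt), which on nickel is known to proceed with retention, should deliver H-4 to the face the oxygen leaves and give 13. Any benzyl ether lost at this stage converges on 14 in step 8.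

**Further compounds**

F1 | step 6 | (S,Z)-allyl aryl ether: 1,3-bis(benzyloxy)-4-{(Z)-3-[3-(benzyloxy)phenoxy]-3-[3,4-bis(benzyloxy)phenyl]prop-1-en-1-yl}-2-methoxybenzene | O(c1cccc(OCc2ccccc2)c1)[C@H](c1ccc(OCc2ccccc2)c(OCc2ccccc2)c1)/C=C\c1ccc(OCc2ccccc2)c(OC)c1OCc1ccccc1
F2 | step 6 | cis-epoxide of F1 (flavan numbering: C2 R, C3 S, C4 S): 2-[2,4-bis(benzyloxy)-3-methoxyphenyl]-3-{[3-(benzyloxy)phenoxy][3,4-bis(benzyloxy)phenyl]methyl}oxirane | O(c1cccc(OCc2ccccc2)c1)[C@H](c1ccc(OCc2ccccc2)c(OCc2ccccc2)c1)[C@H]1O[C@H]1c1ccc(OCc2ccccc2)c(OC)c1OCc1ccccc1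
F3 | step 4 | 1,3-bis(benzyloxy)-2-methoxy-4-[(trimethylsilyl)ethynyl]benzene | COc1c(OCc2ccccc2)ccc(C#C[Si](C)(C)C)c1OCc1ccccc1
F4 | step 4 | 1,3-bis(benzyloxy)-4-ethynyl-2-methoxybenzene | COc1c(OCc2ccccc2)ccc(C#C)c1OCc1ccccc1
F5 | step 4 | (S)-1-[3,4-bis(benzyloxy)phenyl]-3-[2,4-bis(benzyloxy)-3-methoxyphenyl]prop-2-yn-1-ol | O[C@@H](c1ccc(OCc2ccccc2)c(OCc2ccccc2)c1)C#Cc1ccc(OCc2ccccc2)c(OC)c1OCc1ccccc1
F6 | step 7 | 3,4-epoxide of 11 with the oxygen anti to ring B: 7-(benzyloxy)-4-[2,4-bis(benzyloxy)-3-methoxyphenyl]-2-[3,4-bis(benzyloxy)phenyl]-3,4-epoxychroman | C(c1ccccc1)Oc1ccc2c(c1)O[C@H](c1ccc(OCc3ccccc3)c(OCc3ccccc3)c1)[C@H]1O[C@@]21c4ccc(OCc3ccccc3)c(OC)c4OCc3ccccc3
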